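(Readings and results were generated by integration with constants of no real substance, and the scatter is random.)

I decided to reckon these flasks by hand, with one number, before trusting any integration.

| setting | dawn | noon | winter | oak | elm | larch |
|---|---|---|---|---|---|---|
| substrate | 0.30 M | 0.30 M | 0.30 M | 0.30 M | 0.30 M | 0.30 M (fed, over 1.0 h) |
| first nucleophile | 0.90 M | 0.60 M | 1.4 M | 0.900 M | 0.900 M | 0.900 M |
| second nucleophile | 0.45 M | 0.45 M | 0.45 M | 0.450 M (fed, over 1.0 h) | 0.450 M | 0.450 M |
| remark | run made earlier | run made earlier | run made earlier | all else is in the flask from the start; the feed brings no volume worth counting | everything together at the start | all else is in the flask from the start; the feed brings no volume worth counting |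
| time |  |  |  | 2.5 h | 2.5 h | 2.5 h |

| run | time / h | other capture product / % | target / % |
|---|---|---|---|
| dawn | 0.667 | 70.0 | 2.9 |
| dawn | 1.33 | 89.9 | 2.0 |
| dawn | 2.00 | 95.4 | 1.9 |
| dawn | 2.50 | 96.8 | 1.6 |
| noon | 0.833 | 78.5 | 1.9 |
| noon | 1.50 | 92.6 | 1.2 |
| noon | 2.50 | 97.2 | 1.6 |
| noon | 3.00 | 98.6 | 1.0 |
| winter | 0.250 | 34.5 | 4.3 |
| winter | 0.500 | 58.8 | 3.8 |
| winter | 1.33 | 88.6 | 3.6 |
| winter | 3.00 | 96.9 | 1.8 |

(each reading ± 0.3 percentage points)

- reactions considered so far: substrate <-> intermediate; first nucleophile + intermediate <-> target; second nucleophile + intermediate -> other capture product; second nucleophile -> decomposed reagent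

1. the flask that comes out highest in amount of other capture product, in percent of the substrate charged, or "all alike" when all lie within 1.5 percentage points (oak / elm / larch / all alike)
2. other capture product at the end, in percent of the substrate charged, oak
3. other capture product at the end, in percent of the substrate charged, elm
4. other capture product at the end, in percent of the substrate charged, larch

1. First rung, target. Winter showed 4.3% at 0.250 h, less than its 34.5% of other capture product, so I treated target as a small side store.

2. Second rung, substrate. Charge minus both products fell at 1.96 h⁻¹ in dawn and 1.96 h⁻¹ in winter, with 0.90 M against 1.4 M of first nucleophile. So I took substrate's own step as the rate-limiting step of these early readings, with mean life 0.511 h.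

3. Third rung, the feed. It runs 1.0 h, longer than that life, and a steady feed moves a species' mean entry by 0.500 h.

4. Fourth rung, reagent decay. Dawn's capture crept from 95.4% to 96.8% between 2.00 h and 2.50 h, so I assumed its reagent and substrate ended together. Reagent decaying at rate d then needs kA/(kA−d) per substrate, and dawn charged 1.50. That gave d = 0.652 h⁻¹, a mean life of 1.53 h, longer than the feed and shorter than the run.

5. The rule. I replaced the arrival curve by its mean wait w between reagent and substrate. For elm, w is 0.511 h, giving 1.07. This is the reagent cover: c(second nucleophile)·exp(−d·w)/c(substrate), surviving reagent per substrate charged. With a cover below 1, I took second nucleophile as limiting reagent and capture as roughly the cover. Elm has dawn's charges, so the exact rate rule gives it 1 by the choice of d, and the mean errs by 0.0700.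

6. Oak's wait shrinks by 0.500 h, so its cover is 1.49. Larch's wait grows by 0.500 h, so its cover is 0.776. I expected about 77.6% from larch, below the forecast.

The forecast named oak highest, with oak 98%, elm 97% and larch 92%, and of larch it said “reagent runs short, leaving capture incomplete”.

7. Oak gave 98.6%, elm 97.0% and larch 84.3%, so oak came highest.

    substrate ⇌ intermediate (K = 0.110, k = 0.0330 min⁻¹)
    first nucleophile + intermediate ⇌ target (K = 28.0 M⁻¹, k = 25.0 M⁻¹ min⁻¹)
    second nucleophile + intermediate → other capture product (k = 66.0 M⁻¹ min⁻¹)
    second nucleophile → decomposed reagent (k = 0.0100 min⁻¹)

8. Larch's cover stood 6.7 percentage points below its result, and larch ended with 0.0670% of its second nucleophile. Its decomposed reagent was 0.197 M, less than the 0.217 M my cover implied. The neighbouring flask is larch with 0.11 M of second nucleophile. The same wait gives it a cover of 0.190, so I reckoned about 19.0% capture. It held 0% of its second nucleophile at 2.50 h and gave 26.5% other capture product.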